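**Retrosynthetic overview**
1. Target 29 ⇐ lactone 26 by protecting-group exchange (PMB off, acetate on, TBDPS off). The dihydropyranone is the only ring and is closed late by ring-closing metathesis of acrylate ester 25.
2. 25 ⇐ (R)-homoallylic alcohol 24 + 2-substituted acrylic acid 19 (fragment 3, from diethyl malonate, 5-bromo-2-methylpent-2-ene and formaldehyde).
3. Key C–C bond (C5–C6 of the lactone, the only stereocentre): asymmetric carbonyl allylation of enal 13 (fragment 1) with an allylborane made from allylmagnesium bromide (fragment 2).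
4. Enal 13 ⇐ ester aldol addition of tert-butyl 3-(PMB-oxy)propanoate 8 to aldehyde 5, dehydration to the E-enoate, then redox adjustment.
5. Aldehyde 5 ⇐ nerol (supplies the Z-alkene) by silylation and oxidative cleavage of the terminal isopropylidene group.

Assumption: the SMILES is read as (R) at the lactone carbinol, E at the acetoxymethyl-bearing alkene (CH2OAc cis to the chain CH2) and Z (nerol-type) at the hydroxyl-terminated alkene.

**Route**

Step 1
Reactants: 1 nerol [(2Z)-3,7-dimethylocta-2,6-dien-1-ol]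
Product: 2 tert-butyl{[(2Z)-3,7-dimethylocta-2,6-dien-1-yl]oxy}diphenylsilane
Conditions: TBDPSCl, imidazole, DMF, 0 °C → rt
Reagents that add atoms: tert-butyl(chloro)diphenylsilane, CC(C)(C)[Si](Cl)(c1ccccc1)c1ccccc1
Why: Imidazole-promoted silyl ether formation on the only hydroxyl gives a primary allylic TBDPS ether robust enough for every later acidic, basic, reductive and oxidative step.

Step 2
Reactants: 2 neryl TBDPS ether
Product: 3 (6Z)-3-bromo-8-[(tert-butyldiphenylsilyl)oxy]-2,6-dimethyloct-6-en-2-ol (racemic)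
Conditions: NBS, THF/H2O (3:1), 0 °C
Reagents that add atoms: N-bromosuccinimide, O=C1CCC(=O)N1Br; water, O
Why: Electrophilic bromohydrin formation is selective for the electron-rich terminal alkene because the other alkene is deactivated and shielded by the allylic silyloxy group, water opens the bromonium ion at the tertiary carbon, and the racemic C–Br centre is destroyed in step 4.

Step 3
Reactants: 3 bromohydrin
Product: 4 tert-butyl{[(2Z)-5-(3,3-dimethyloxiran-2-yl)-3-methylpent-2-en-1-yl]oxy}diphenylsilane (racemic)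
Conditions: K2CO3, MeOH, rt
Reagents that add atoms: none
Why: Intramolecular Williamson etherification of the vicinal bromohydrin closes the epoxide quickly and leaves the silyl ether and the Z-alkene untouched.

Step 4
Reactants: 4 epoxide
Product: 5 (4Z)-6-[(tert-butyldiphenylsilyl)oxy]-4-methylhex-4-enal
Conditions: H5IO6, THF/H2O, 0 °C → rt
Reagents that add atoms: none
Why: Periodic acid hydrolyses the trisubstituted epoxide and cleaves the resulting diol in the same pot (Malaprade glycol cleavage), so the aldehyde keeps the former epoxide oxygen while the Z-trisubstituted alkene is inert.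

Step 5
Reactants: 6 4-methoxybenzyl alcohol; 7 tert-butyl acrylate
Product: 8 tert-butyl 3-[(4-methoxybenzyl)oxy]propanoate
Conditions: NaH (0.1 equiv), THF, 0 °C → rt
Reagents that add atoms: none
Why: Base-catalysed oxa-Michael addition of the benzylic alkoxide to the acrylate needs only catalytic base, and the tert-butyl ester prevents transesterification.

Step 6
Reactants: 8 tert-butyl 3-[(4-methoxybenzyl)oxy]propanoate; 5 aldehyde
Product: 9 tert-butyl (6Z)-8-[(tert-butyldiphenylsilyl)oxy]-3-hydroxy-2-{[(4-methoxybenzyl)oxy]methyl}-6-methyloct-6-enoate (diastereomer mixture)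
Conditions: LiN(iPr)2, THF, −78 °C; then 5, −78 °C; NH4Cl (aq)
Reagents that add atoms: none
Why: Intermolecular ester-enolate aldol addition of the lithium enolate of 8, kept at −78 °C to avoid β-alkoxide loss, onto the unhindered aldehyde joins the two pieces, and the two new stereocentres need no control because step 7 removes both.

Step 7
Reactants: 9 aldol adduct
Product: 11 tert-butyl (2E,6Z)-8-[(tert-butyldiphenylsilyl)oxy]-2-{[(4-methoxybenzyl)oxy]methyl}-6-methylocta-2,6-dienoate, via mesylate 10 (not isolated)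
Conditions: MsCl, Et3N, CH2Cl2, 0 °C; then DBU, 0 °C → rt
Reagents that add atoms: none
Why: Mesylation followed by DBU-promoted E1cB elimination converges both diastereomers on the thermodynamically preferred (2E)-enoate, in which the chain is trans to the ester and cis to the CH2OPMB group as the target requires.

Step 8
Reactants: 11 enoate
Product: 12 (2Z,6Z)-8-[(tert-butyldiphenylsilyl)oxy]-2-{[(4-methoxybenzyl)oxy]methyl}-6-methylocta-2,6-dien-1-ol
Conditions: iBu2AlH, CH2Cl2, −78 → 0 °C; KNaC4H4O6 (aq)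
Reagents that add atoms: none
Why: 1,2-Reduction of the enoate by iBu2AlH gives the allylic alcohol without touching the alkene geometry, the silyl ether or the PMB ether (the descriptor changes to 2Z only through the priority rules).

Step 9
Reactants: 12 allylic alcohol
Product: 13 (2E,6Z)-8-[(tert-butyldiphenylsilyl)oxy]-2-{[(4-methoxybenzyl)oxy]methyl}-6-methylocta-2,6-dienal
Conditions: MnO2, CH2Cl2, rt
Reagents that add atoms: none
Why: Chemoselective allylic oxidation with MnO2 stops at the aldehyde and gives the stable (E)-enal without affecting the other alkene or the ethers.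

Step 10
Reactants: 14 diethyl malonate; 15 5-bromo-2-methylpent-2-ene
Product: 16 diethyl 2-(4-methylpent-3-en-1-yl)propanedioate
Conditions: NaOEt, EtOH, reflux (14 in 1.5-fold excess)
Reagents that add atoms: none
Why: Malonic ester alkylation is a clean SN2 reaction of the sodiomalonate on the primary bromide, and excess malonate suppresses dialkylation.

Step 11
Reactants: 16 alkylated malonate
Product: 17 2-(4-methylpent-3-en-1-yl)propanedioic acid
Conditions: KOH, EtOH/H2O, reflux; then cold 1 M HCl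
Reagents that add atoms: potassium hydroxide, [K+].[OH-]
Why: Saponification of both esters followed by cold acidification gives the substituted malonic acid without decarboxylation or hydration of the trisubstituted alkene.

Step 12
Reactants: 17 substituted malonic acid
Product: 19 6-methyl-2-methylidenehept-5-enoic acid, via Mannich base 18 (not isolated)
Conditions: (CH2O)n, Et2NH, EtOAc, reflux
Reagents that add atoms: formaldehyde (as paraformaldehyde), C=O
Why: Mannich aminomethylation of the malonic acid followed by decarboxylative elimination of the amine delivers the 2-substituted acrylic acid directly.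

Step 13
Reactants: 13 enal; 20 allylmagnesium bromide; 21 (+)-B-methoxydiisopinocampheylborane [(+)-Ipc2BOMe, from (−)-α-pinene]
Product: 24 (4R,5E,9Z)-11-[(tert-butyldiphenylsilyl)oxy]-5-{[(4-methoxybenzyl)oxy]methyl}-9-methylundeca-1,5,9-trien-4-ol, via B-allyldiisopinocampheylborane 22 (not isolated), via diisopinocampheylborinate ester 23 (not isolated)
Conditions: 21 + 20, Et2O, 0 °C → rt; then 13, −78 °C; then NaOH, H2O2 (aq), rt
Reagents that add atoms: none
Why: Brown asymmetric allylboration is a carbonyl allylation through a chair Zimmerman–Traxler transition state in which the isopinocampheyl groups of the (−)-α-pinene series (the reagent usually sold as (−)-Ipc2B(allyl)) direct the allyl group to the Re face of the enal, forming the key C–C bond and setting the (4R) carbinol that becomes C6 of the lactone, typically in at least 90% ee for α-branched enals.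

Step 14
Reactants: 24 (R)-homoallylic alcohol; 19 6-methyl-2-methylidenehept-5-enoic acid
Product: 25 (4R,5E,9Z)-11-[(tert-butyldiphenylsilyl)oxy]-5-{[(4-methoxybenzyl)oxy]methyl}-9-methylundeca-1,5,9-trien-4-yl 6-methyl-2-methylidenehept-5-enoate
Conditions: DCC, DMAP (cat.), CH2Cl2, 0 °C → rt
Reagents that add atoms: none
Why: Steglich esterification acylates the secondary allylic alcohol under neutral conditions with retention at the stereocentre.

Step 15
Reactants: 25 acrylate ester
Product: 26 (6R)-6-[(2E,6Z)-8-[(tert-butyldiphenylsilyl)oxy]-1-[(4-methoxybenzyl)oxy]-6-methylocta-2,6-dien-2-yl]-3-(4-methylpent-3-en-1-yl)-5,6-dihydro-2H-pyran-2-one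
Conditions: second-generation Grubbs catalyst RuCl2(=CHPh)(PCy3)(H2IMes) (10 mol %), CH2Cl2 (0.005 M), 40 °C
Reagents that add atoms: none
Why: In this ring-closing metathesis the catalyst loads on the monosubstituted alkene and closes onto the 1,1-disubstituted acrylate alkene to give the six-membered α,β-unsaturated lactone with loss of ethene, while the three trisubstituted alkenes are unreactive and cannot form unstrained rings.

Step 16
Reactants: 26 lactone
Product: 27 (6R)-6-[(2E,6Z)-8-[(tert-butyldiphenylsilyl)oxy]-1-hydroxy-6-methylocta-2,6-dien-2-yl]-3-(4-methylpent-3-en-1-yl)-5,6-dihydro-2H-pyran-2-one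
Conditions: DDQ, CH2Cl2/pH 7 phosphate buffer, 0 °C
Reagents that add atoms: none
Why: Oxidative PMB ether cleavage by DDQ (benzylic hydride abstraction then hydrolysis) frees only the primary allylic alcohol and leaves the TBDPS ether and the lactone intact.

Step 17
Reactants: 27 primary allylic alcohol
Product: 28 (2E,6Z)-8-[(tert-butyldiphenylsilyl)oxy]-6-methyl-2-[(2R)-5-(4-methylpent-3-en-1-yl)-6-oxo-3,6-dihydro-2H-pyran-2-yl]octa-2,6-dien-1-yl acetate
Conditions: Ac2O, pyridine, DMAP (cat.), CH2Cl2, 0 °C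
Reagents that add atoms: acetic anhydride, CC(=O)OC(C)=O
Why: DMAP-catalysed acylation of the single free hydroxyl installs the acetate.

Step 18
Reactants: 28 silyl-protected acetate
Product: 29 (2E,6Z)-8-hydroxy-6-methyl-2-[(2R)-5-(4-methylpent-3-en-1-yl)-6-oxo-3,6-dihydro-2H-pyran-2-yl]octa-2,6-dien-1-yl acetate (target)
Conditions: HF·pyridine, pyridine, THF, 0 °C → rt
Reagents that add atoms: none
Why: Fluoride-mediated desilylation under buffered non-basic conditions removes the TBDPS group without cleaving the allylic acetate or opening the base-sensitive dihydropyranone, so the (R) centre and both alkene geometries reach the target unchanged.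

**Compound list**
1 | nerol, (2Z)-3,7-dimethylocta-2,6-dien-1-ol | CC(C)=CCC/C(C)=C\CO | starting material
2 | tert-butyl{[(2Z)-3,7-dimethylocta-2,6-dien-1-yl]oxy}diphenylsilane | CC(C)=CCC/C(C)=C\CO[Si](c1ccccc1)(c1ccccc1)C(C)(C)C | intermediate
3 | (6Z)-3-bromo-8-[(tert-butyldiphenylsilyl)oxy]-2,6-dimethyloct-6-en-2-ol (racemic) | CC(C)(O)C(Br)CC/C(C)=C\CO[Si](c1ccccc1)(c1ccccc1)C(C)(C)C | intermediate
4 | tert-butyl{[(2Z)-5-(3,3-dimethyloxiran-2-yl)-3-methylpent-2-en-1-yl]oxy}diphenylsilane (racemic) | CC1(C)OC1CC/C(C)=C\CO[Si](c1ccccc1)(c1ccccc1)C(C)(C)C | intermediate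
5 | (4Z)-6-[(tert-butyldiphenylsilyl)oxy]-4-methylhex-4-enal | O=CCC/C(C)=C\CO[Si](c1ccccc1)(c1ccccc1)C(C)(C)C | intermediate
6 | 4-methoxybenzyl alcohol | COc1ccc(CO)cc1 | starting material
7 | tert-butyl acrylate | C=CC(=O)OC(C)(C)C | starting material
8 | tert-butyl 3-[(4-methoxybenzyl)oxy]propanoate | COc1ccc(COCCC(=O)OC(C)(C)C)cc1 | intermediate
9 | tert-butyl (6Z)-8-[(tert-butyldiphenylsilyl)oxy]-3-hydroxy-2-{[(4-methoxybenzyl)oxy]methyl}-6-methyloct-6-enoate (diastereomer mixture) | COc1ccc(COCC(C(O)CC/C(C)=C\CO[Si](c2ccccc2)(c2ccccc2)C(C)(C)C)C(=O)OC(C)(C)C)cc1 | intermediate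
10 | 3-O-methanesulfonate of 9 | COc1ccc(COCC(C(OS(C)(=O)=O)CC/C(C)=C\CO[Si](c2ccccc2)(c2ccccc2)C(C)(C)C)C(=O)OC(C)(C)C)cc1 | intermediate
11 | tert-butyl (2E,6Z)-8-[(tert-butyldiphenylsilyl)oxy]-2-{[(4-methoxybenzyl)oxy]methyl}-6-methylocta-2,6-dienoate | COc1ccc(COC/C(=C\CC/C(C)=C\CO[Si](c2ccccc2)(c2ccccc2)C(C)(C)C)C(=O)OC(C)(C)C)cc1 | intermediate
12 | (2Z,6Z)-8-[(tert-butyldiphenylsilyl)oxy]-2-{[(4-methoxybenzyl)oxy]methyl}-6-methylocta-2,6-dien-1-ol | COc1ccc(COC/C(=C\CC/C(C)=C\CO[Si](c2ccccc2)(c2ccccc2)C(C)(C)C)CO)cc1 | intermediate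
13 | (2E,6Z)-8-[(tert-butyldiphenylsilyl)oxy]-2-{[(4-methoxybenzyl)oxy]methyl}-6-methylocta-2,6-dienal | COc1ccc(COC/C(=C\CC/C(C)=C\CO[Si](c2ccccc2)(c2ccccc2)C(C)(C)C)C=O)cc1 | intermediate
14 | diethyl malonate | CCOC(=O)CC(=O)OCC | starting material
15 | 5-bromo-2-methylpent-2-ene | CC(C)=CCCBr | starting material
16 | diethyl 2-(4-methylpent-3-en-1-yl)propanedioate | CCOC(=O)C(CCC=C(C)C)C(=O)OCC | intermediate
17 | 2-(4-methylpent-3-en-1-yl)propanedioic acid | CC(C)=CCCC(C(=O)O)C(=O)O | intermediate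
18 | 2-[(diethylamino)methyl]-2-(4-methylpent-3-en-1-yl)propanedioic acid | CCN(CC)CC(CCC=C(C)C)(C(=O)O)C(=O)O | intermediate
19 | 6-methyl-2-methylidenehept-5-enoic acid | C=C(CCC=C(C)C)C(=O)O | intermediate
20 | allylmagnesium bromide | C=CC[Mg]Br | starting material
21 | (+)-B-methoxydiisopinocampheylborane, (−)-α-pinene series | COB([C@H]1C[C@H]2C[C@@H]([C@@H]1C)C2(C)C)[C@H]1C[C@H]2C[C@@H]([C@@H]1C)C2(C)C | starting material
22 | B-allyldiisopinocampheylborane, (−)-α-pinene series | C=CCB([C@H]1C[C@H]2C[C@@H]([C@@H]1C)C2(C)C)[C@H]1C[C@H]2C[C@@H]([C@@H]1C)C2(C)C | intermediate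
23 | (4R,5E,9Z)-11-[(tert-butyldiphenylsilyl)oxy]-5-{[(4-methoxybenzyl)oxy]methyl}-9-methylundeca-1,5,9-trien-4-yl diisopinocampheylborinate | COc1ccc(COC/C(=C\CC/C(C)=C\CO[Si](c2ccccc2)(c2ccccc2)C(C)(C)C)[C@H](OB([C@H]2C[C@H]3C[C@@H]([C@@H]2C)C3(C)C)[C@H]2C[C@H]3C[C@@H]([C@@H]2C)C3(C)C)CC=C)cc1 | intermediate
24 | (4R,5E,9Z)-11-[(tert-butyldiphenylsilyl)oxy]-5-{[(4-methoxybenzyl)oxy]methyl}-9-methylundeca-1,5,9-trien-4-ol | COc1ccc(COC/C(=C\CC/C(C)=C\CO[Si](c2ccccc2)(c2ccccc2)C(C)(C)C)[C@H](O)CC=C)cc1 | intermediate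
25 | (4R,5E,9Z)-11-[(tert-butyldiphenylsilyl)oxy]-5-{[(4-methoxybenzyl)oxy]methyl}-9-methylundeca-1,5,9-trien-4-yl 6-methyl-2-methylidenehept-5-enoate | COc1ccc(COC/C(=C\CC/C(C)=C\CO[Si](c2ccccc2)(c2ccccc2)C(C)(C)C)[C@H](OC(=O)C(=C)CCC=C(C)C)CC=C)cc1 | intermediate
26 | (6R)-6-[(2E,6Z)-8-[(tert-butyldiphenylsilyl)oxy]-1-[(4-methoxybenzyl)oxy]-6-methylocta-2,6-dien-2-yl]-3-(4-methylpent-3-en-1-yl)-5,6-dihydro-2H-pyran-2-one | COc1ccc(COC/C(=C\CC/C(C)=C\CO[Si](c2ccccc2)(c2ccccc2)C(C)(C)C)[C@H]2CC=C(CCC=C(C)C)C(=O)O2)cc1 | intermediate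
27 | (6R)-6-[(2E,6Z)-8-[(tert-butyldiphenylsilyl)oxy]-1-hydroxy-6-methylocta-2,6-dien-2-yl]-3-(4-methylpent-3-en-1-yl)-5,6-dihydro-2H-pyran-2-one | OC/C(=C\CC/C(C)=C\CO[Si](c1ccccc1)(c1ccccc1)C(C)(C)C)[C@H]1CC=C(CCC=C(C)C)C(=O)O1 | intermediate
28 | (2E,6Z)-8-[(tert-butyldiphenylsilyl)oxy]-6-methyl-2-[(2R)-5-(4-methylpent-3-en-1-yl)-6-oxo-3,6-dihydro-2H-pyran-2-yl]octa-2,6-dien-1-yl acetate | CC(=O)OC/C(=C\CC/C(C)=C\CO[Si](c1ccccc1)(c1ccccc1)C(C)(C)C)[C@H]1CC=C(CCC=C(C)C)C(=O)O1 | intermediate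
29 | (2E,6Z)-8-hydroxy-6-methyl-2-[(2R)-5-(4-methylpent-3-en-1-yl)-6-oxo-3,6-dihydro-2H-pyran-2-yl]octa-2,6-dien-1-yl acetate | CC(=O)OC/C(=C\CC/C(C)=C\CO)[C@H]1CC=C(CCC=C(C)C)C(=O)O1 | target

**Totals**
Total step count: 18.
Longest linear sequence: 14 steps (1–4, 6–9, 13–18, from nerol).

**Three steps most likely to fail**

Step 7 (E-selective elimination, which also depends on the β-alkoxy ester enolate of step 6). The risk is a poor E/Z ratio or β-alkoxide loss. The fallback sets out from 5 and comes back at 12. A Morita–Baylis–Hillman reaction of 5 with methyl acrylate (DABCO, neat, rt) gives the Morita–Baylis–Hillman alcohol F1. Ac2O/DMAP gives its acetate F2. DABCO in THF at reflux moves the acetate to the primary position by two SN2' steps under thermodynamic control and gives the (2E)-2-(acetoxymethyl) enoate F3. K2CO3 in MeOH gives the (2E)-2-(hydroxymethyl) enoate F4. 4-Methoxybenzyl 2,2,2-trichloroacetimidate with catalytic camphorsulfonic acid gives the PMB ether methyl ester F5, and iBu2AlH reduction of F5 gives 12.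

Step 13 (asymmetric allylation). The risk is insufficient ee or a sluggish reaction with the α-branched enal. The fallback sets out from 13 and comes back at 24. Addition of 20 to 13 in THF at −78 °C gives the racemic alcohol F6. Dess–Martin periodinane buffered by NaHCO3 gives the allyl alkenyl ketone F7. Corey–Bakshi–Shibata reduction with the (S)-2-methyl-oxazaborolidine catalyst and catecholborane in toluene at −78 °C then gives 24; the α-branched alkenyl group acts as the large substituent, and catecholborane is used so that the terminal alkene is not hydroborated.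

Step 15 (ring-closing metathesis to a trisubstituted lactone alkene). The risk is slow closure or oligomerisation. The fallback sets out from 13 and comes back at 26, building the lactone by an aldol/olefination sequence instead.
- Acetate aldol addition of the tin enolate of (4S)-3-acetyl-4-(propan-2-yl)-1,3-thiazolidine-2-thione (Sn(OTf)2, N-ethylpiperidine, CH2Cl2, −78 °C) to 13 gives the (3R)-aldol adduct F8. The (4S)-isopropyl group shields one face of the chelated enolate, and the minor diastereomer is removed by chromatography.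
- TESCl/imidazole gives its triethylsilyl ether F9.
- iBu2AlH at −78 °C cleaves the auxiliary and gives the β-silyloxy aldehyde F10.
- Alkylation of methyl bis(2,2,2-trifluoroethyl)phosphonoacetate with 15 (NaH, DMF) gives the phosphonate F11.
- Still–Gennari olefination of F10 with F11 (KN(SiMe3)2, 18-crown-6, THF, −78 °C) gives the (2Z)-enoate F12.
- PPTS in MeOH removes the triethylsilyl group, and the Z-configured δ-hydroxy ester lactonises to 26.

**Further compounds**
F1 | step 7 | methyl (6Z)-8-[(tert-butyldiphenylsilyl)oxy]-3-hydroxy-6-methyl-2-methylideneoct-6-enoate (racemic) | C=C(C(O)CC/C(C)=C\CO[Si](c1ccccc1)(c1ccccc1)C(C)(C)C)C(=O)OC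
F2 | step 7 | methyl (6Z)-3-acetoxy-8-[(tert-butyldiphenylsilyl)oxy]-6-methyl-2-methylideneoct-6-enoate (racemic) | C=C(C(OC(C)=O)CC/C(C)=C\CO[Si](c1ccccc1)(c1ccccc1)C(C)(C)C)C(=O)OC
F3 | step 7 | methyl (2E,6Z)-2-(acetoxymethyl)-8-[(tert-butyldiphenylsilyl)oxy]-6-methylocta-2,6-dienoate | COC(=O)/C(COC(C)=O)=C/CC/C(C)=C\CO[Si](c1ccccc1)(c1ccccc1)C(C)(C)C
F4 | step 7 | methyl (2E,6Z)-8-[(tert-butyldiphenylsilyl)oxy]-2-(hydroxymethyl)-6-methylocta-2,6-dienoate | COC(=O)/C(CO)=C/CC/C(C)=C\CO[Si](c1ccccc1)(c1ccccc1)C(C)(C)C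
F5 | step 7 | methyl (2E,6Z)-8-[(tert-butyldiphenylsilyl)oxy]-2-{[(4-methoxybenzyl)oxy]methyl}-6-methylocta-2,6-dienoate | COC(=O)/C(COCc1ccc(OC)cc1)=C/CC/C(C)=C\CO[Si](c1ccccc1)(c1ccccc1)C(C)(C)C
F6 | step 13 | racemic (5E,9Z)-11-[(tert-butyldiphenylsilyl)oxy]-5-{[(4-methoxybenzyl)oxy]methyl}-9-methylundeca-1,5,9-trien-4-ol | COc1ccc(COC/C(=C\CC/C(C)=C\CO[Si](c2ccccc2)(c2ccccc2)C(C)(C)C)C(O)CC=C)cc1
F7 | step 13 | (5E,9Z)-11-[(tert-butyldiphenylsilyl)oxy]-5-{[(4-methoxybenzyl)oxy]methyl}-9-methylundeca-1,5,9-trien-4-one | COc1ccc(COC/C(=C\CC/C(C)=C\CO[Si](c2ccccc2)(c2ccccc2)C(C)(C)C)C(=O)CC=C)cc1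
F8 | step 15 | (3R,4E,8Z)-10-[(tert-butyldiphenylsilyl)oxy]-3-hydroxy-4-{[(4-methoxybenzyl)oxy]methyl}-8-methyl-1-[(4S)-4-(propan-2-yl)-2-sulfanylidene-1,3-thiazolidin-3-yl]deca-4,8-dien-1-one | COc1ccc(COC/C(=C\CC/C(C)=C\CO[Si](c2ccccc2)(c2ccccc2)C(C)(C)C)[C@H](O)CC(=O)N2[C@@H](C(C)C)CSC2=S)cc1
F9 | step 15 | 3-O-triethylsilyl ether of F8 | COc1ccc(COC/C(=C\CC/C(C)=C\CO[Si](c2ccccc2)(c2ccccc2)C(C)(C)C)[C@H](O[Si](CC)(CC)CC)CC(=O)N2[C@@H](C(C)C)CSC2=S)cc1
F10 | step 15 | (3R,4E,8Z)-10-[(tert-butyldiphenylsilyl)oxy]-4-{[(4-methoxybenzyl)oxy]methyl}-8-methyl-3-[(triethylsilyl)oxy]deca-4,8-dienal | COc1ccc(COC/C(=C\CC/C(C)=C\CO[Si](c2ccccc2)(c2ccccc2)C(C)(C)C)[C@H](O[Si](CC)(CC)CC)CC=O)cc1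
F11 | step 15 | methyl 2-[bis(2,2,2-trifluoroethoxy)phosphoryl]-6-methylhept-5-enoate | COC(=O)C(CCC=C(C)C)P(=O)(OCC(F)(F)F)OCC(F)(F)F
F12 | step 15 | methyl (2Z,5R,6E,10Z)-12-[(tert-butyldiphenylsilyl)oxy]-6-{[(4-methoxybenzyl)oxy]methyl}-10-methyl-2-(4-methylpent-3-en-1-yl)-5-[(triethylsilyl)oxy]dodeca-2,6,10-trienoate | COC(=O)/C(CCC=C(C)C)=C\C[C@@H](O[Si](CC)(CC)CC)/C(COCc1ccc(OC)cc1)=C/CC/C(C)=C\CO[Si](c1ccccc1)(c1ccccc1)C(C)(C)C
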